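## Retrosynthetic overview

1. The target is traced back to a bridged benzoxepine by Rieche diformylation, hydrogenation/debenzylation and SN1 methallylation of a DDQ-derived benzylic ether; this sets the benzylic stereocentre last.
2. The cyclopropane comes from dibromocarbene addition and cuprate methylation on the ring alkene; the oxepane C–O bond comes from a copper-mediated intramolecular aryl etherification of a tertiary cis-hydrindenol.
3. The cis-hydrindene alkene comes from reductive 1,3-transposition of a Robinson-annulation enone; the secondary methyl group on the six-membered carbocycle comes from hydroxyl-directed AlMe3 addition to the derived p-quinol-type dienone.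
4. The quaternary carbon and the first stereocentres come from ketoreductase desymmetrisation of an achiral 2-arylmethyl-2-methylcyclopentane-1,3-dione.
5. Ring order: arene and cyclopentane (bought) → cyclohexene → oxepane → cyclopropane.

Labels: Ar = 2,4-bis(benzyloxy)-6-bromophenyl. Compounds 16–23 carry indene locants. Compounds 24–33 carry the atom labels of the target SMILES read left to right: C5 benzylic carbon, C13 ether carbon, C14/C15 cyclopentane CH2, C16 quaternary C–CH3, C17 ring-fusion CH, C18/C19 cyclopropane CH, C21 CH–CH3, O7/O9 phenol oxygens.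

Assumption: a screened ketoreductase variant with the usual (2S,3S) preference for 2,2-disubstituted cyclopentane-1,3-diones accepts dione 9.

## Route

Step 1
Reactants: 1 5-bromobenzene-1,3-diol; 2 benzyl bromide
Product: 3 1,3-bis(benzyloxy)-5-bromobenzene
Conditions: BnBr (2.2 equiv in all), K2CO3 (3 equiv), DMF, 60 °C
Reagents that add atoms: benzyl bromide BrCc1ccccc1
Why: Twofold Williamson ether synthesis in which each phenol takes up one benzyl group, so a second equivalent of 2 is consumed as the atom-adding reagent; no stereocentre is formed.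

Step 2
Reactants: 3 1,3-bis(benzyloxy)-5-bromobenzene
Product: 5 2,4-bis(benzyloxy)-6-bromobenzaldehyde, via iminium chloride 4 (not isolated)
Conditions: POCl3, DMF, 90 °C; then H2O, 25 °C
Reagents that add atoms: N,N-dimethylformamide CN(C)C=O; water O
Why: Vilsmeier–Haack formylation occurs ortho/para to both ethers, at the position next to Br and not at the more hindered one between the two OBn groups.

Step 3
Reactants: 5 2,4-bis(benzyloxy)-6-bromobenzaldehyde; 6 cyclopentane-1,3-dione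
Product: 8 2-{[2,4-bis(benzyloxy)-6-bromophenyl]methyl}cyclopentane-1,3-dione, via alkylidene dione 7 (not isolated)
Conditions: diethyl 2,6-dimethyl-1,4-dihydropyridine-3,5-dicarboxylate (1.1 equiv), piperidine (10 mol %), AcOH (10 mol %), CH2Cl2, 25 °C
Reagents that add atoms: none
Why: Knoevenagel condensation followed by Hantzsch-ester transfer hydrogenation (organocatalytic reductive alkylation) gives only the mono-C-alkylated dione.

Step 4
Reactants: 8 2-{[2,4-bis(benzyloxy)-6-bromophenyl]methyl}cyclopentane-1,3-dione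
Product: 9 2-{[2,4-bis(benzyloxy)-6-bromophenyl]methyl}-2-methylcyclopentane-1,3-dione
Conditions: NaOH (1.0 equiv), MeI (3 equiv), H2O/1,4-dioxane, 65 °C
Reagents that add atoms: iodomethane CI
Why: C-alkylation of the dione enolate by soft MeI creates the quaternary carbon; the product keeps a mirror plane and is achiral.

Step 5
Reactants: 9 2-{[2,4-bis(benzyloxy)-6-bromophenyl]methyl}-2-methylcyclopentane-1,3-dione
Product: 10 (2S,3S)-2-(ArCH2)-3-hydroxy-2-methylcyclopentan-1-one
Conditions: ketoreductase (NADPH-dependent carbonyl reductase), NADP+ (cat.), i-PrOH (15% v/v), phosphate buffer pH 7.0, DMSO (10% v/v), 30 °C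
Reagents that add atoms: none
Why: Enzymatic desymmetrising carbonyl reduction; the ketoreductase reduces one enantiotopic C=O from one face, setting the quaternary (2S) and carbinol (3S) centres with OH cis to ArCH2.

Step 6
Reactants: 10 (2S,3S)-2-(ArCH2)-3-hydroxy-2-methylcyclopentan-1-one
Product: 11 (2S,3S)-2-(ArCH2)-2-methyl-3-(triisopropylsilyloxy)cyclopentan-1-one
Conditions: i-Pr3SiOTf, 2,6-lutidine, CH2Cl2, 0 → 25 °C
Reagents that add atoms: tri(propan-2-yl)silyl trifluoromethanesulfonate CC(C)[Si](OS(=O)(=O)C(F)(F)F)(C(C)C)C(C)C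
Why: Silyl ether formation blocks retro-aldol opening and makes the ArCH2 face of the ring the clearly hindered one.

Step 7
Reactants: 11 (2S,3S)-2-(ArCH2)-2-methyl-3-(triisopropylsilyloxy)cyclopentan-1-one
Product: 13 (2S,3S)-2-(ArCH2)-2-methyl-5-(triethylsilyloxy)-3-(triisopropylsilyloxy)cyclopentan-1-one (C5 epimers), via triethylsilyl enol ether 12 (not isolated)
Conditions: LiN(i-Pr)2, Et3SiCl, THF, −78 °C; then mCPBA, NaHCO3, CH2Cl2, 0 °C
Reagents that add atoms: chlorotriethylsilane CC[Si](Cl)(CC)CC; 3-chloroperbenzoic acid OOC(=O)c1cccc(Cl)c1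
Why: Rubottom oxidation at the only enolisable position; the new carbinol centre is a mixture that is flattened again in step 8.

Step 8
Reactants: 13 (2S,3S)-2-(ArCH2)-2-methyl-5-(triethylsilyloxy)-3-(triisopropylsilyloxy)cyclopentan-1-one (C5 epimers)
Product: 15 (2S,3S,5R)-2-(ArCH2)-2-methyl-5-(3-oxobutyl)-5-(triethylsilyloxy)-3-(triisopropylsilyloxy)cyclopentan-1-one, via bis-silyl enediol ether 14 (not isolated)
Conditions: KN(SiMe3)2, Me3SiCl, THF, −78 °C; then methyl vinyl ketone, Sc(OTf)3 (10 mol %), CH2Cl2, −78 → −40 °C; aq. NaHCO3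
Reagents that add atoms: methyl vinyl ketone CC(=O)C=C
Why: Mukaiyama–Michael addition; the enone approaches C5 from the face opposite the 3-silyloxy and ArCH2 groups, so the OSiEt3 group ends cis to both (5R).

Step 9
Reactants: 15 (2S,3S,5R)-2-(ArCH2)-2-methyl-5-(3-oxobutyl)-5-(triethylsilyloxy)-3-(triisopropylsilyloxy)cyclopentan-1-one
Product: 16 (2S,3R,7aR)-3-(ArCH2)-3-methyl-7a-(triethylsilyloxy)-2-(triisopropylsilyloxy)-1,2,3,6,7,7a-hexahydro-5H-inden-5-one
Conditions: KOt-Bu (0.5 equiv), t-BuOH/THF, 40 °C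
Reagents that add atoms: none
Why: Intramolecular aldol condensation (second stage of a Robinson annulation); the ring ketone has no α-hydrogen, so only the methyl-ketone enolate can close the six-membered enone.

Step 10
Reactants: 16 (2S,3R,7aR)-3-(ArCH2)-3-methyl-7a-(triethylsilyloxy)-2-(triisopropylsilyloxy)-1,2,3,6,7,7a-hexahydro-5H-inden-5-one
Product: 19 (2S,3R,7aS)-3-(ArCH2)-3-methyl-7a-(triethylsilyloxy)-2-(triisopropylsilyloxy)-1,2,3,7a-tetrahydro-5H-inden-5-one, via selenide 17 (not isolated), via selenoxide 18 (not isolated)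
Conditions: LiN(i-Pr)2, THF, −78 °C; PhSeBr; then 30% H2O2, pyridine, CH2Cl2, 0 → 25 °C
Reagents that add atoms: none
Why: Kinetic α′-selenation and selenoxide syn-elimination (Reich) introduce the C6=C7 double bond without palladium, which the aryl bromide would not tolerate.

Step 11
Reactants: 19 (2S,3R,7aS)-3-(ArCH2)-3-methyl-7a-(triethylsilyloxy)-2-(triisopropylsilyloxy)-1,2,3,7a-tetrahydro-5H-inden-5-one
Product: 20 (2S,3R,7aS)-3-(ArCH2)-7a-hydroxy-3-methyl-2-(triisopropylsilyloxy)-1,2,3,7a-tetrahydro-5H-inden-5-one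
Conditions: HF·pyridine, pyridine, THF, 0 °C
Reagents that add atoms: none
Why: Selective cleavage of the triethylsilyl ether (the triisopropylsilyl ether survives) frees the p-quinol-type tertiary alcohol.

Step 12
Reactants: 20 (2S,3R,7aS)-3-(ArCH2)-7a-hydroxy-3-methyl-2-(triisopropylsilyloxy)-1,2,3,7a-tetrahydro-5H-inden-5-one
Product: 21 (2S,3R,7S,7aS)-3-(ArCH2)-7a-hydroxy-3,7-dimethyl-2-(triisopropylsilyloxy)-1,2,3,6,7,7a-hexahydro-5H-inden-5-one
Conditions: AlMe3 (3.5 equiv), CH2Cl2, −78 → 0 °C; aq. KNaC4H4O6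
Reagents that add atoms: trimethylaluminium C[Al](C)C
Why: Hydroxyl-directed conjugate addition; the aluminium alkoxide delivers methyl to C7, the only unsubstituted β-carbon, on the face of the OH.

Step 13
Reactants: 21 (2S,3R,7S,7aS)-3-(ArCH2)-7a-hydroxy-3,7-dimethyl-2-(triisopropylsilyloxy)-1,2,3,6,7,7a-hexahydro-5H-inden-5-one
Product: 23 (2S,3R,3aR,7S,7aS)-3-(ArCH2)-3,7-dimethyl-2-(triisopropylsilyloxy)-2,3,3a,6,7,7a-hexahydro-1H-inden-7a-ol, via tosylhydrazone 22 (not isolated)
Conditions: TsNHNH2, EtOH, 25 °C; then catecholborane (3 equiv), CHCl3, 0 °C; then NaOAc·3H2O, 65 °C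
Reagents that add atoms: none
Why: Kabalka reductive 1,3-transposition; hydride adds to C5 anti to the angular 7a-oxygen substituent and the allylic diazene then passes its hydrogen suprafacially to C3a with loss of N2, giving the cis ring fusion and the C4=C5 alkene.

Step 14
Reactants: 23 (2S,3R,3aR,7S,7aS)-3-(ArCH2)-3,7-dimethyl-2-(triisopropylsilyloxy)-2,3,3a,6,7,7a-hexahydro-1H-inden-7a-ol
Product: 24 bridged aryl ether (23 whose 7a-oxygen is bonded to the former C–Br carbon)
Conditions: CuI (20 mol %), 2,2′-bipyridine (40 mol %), KOt-Bu (2 equiv), DMF, 120 °C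
Reagents that add atoms: none
Why: Intramolecular Ullmann-type aryl etherification; the tertiary alkoxide and ArCH2 are cis-1,3 on the cyclopentane, so the seven-membered ether bridge can close without touching a stereocentre.

Step 15
Reactants: 24 bridged aryl ether
Product: 25 dibromocyclopropane (24 carrying CBr2 across C18=C19)
Conditions: CHBr3, KOt-Bu, pentane, −10 → 25 °C
Reagents that add atoms: bromoform BrC(Br)Br
Why: Dibromocarbene [2+1] cycloaddition to the only alkene from the convex face (side of H-17 and the ether oxygen, away from the cyclopentane and its C-methyl) gives the cyclopropane cis to H-17.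

Step 16
Reactants: 25 dibromocyclopropane
Product: 26 gem-dimethylcyclopropane (25 with both Br replaced by CH3)
Conditions: Me2CuLi (6 equiv, from MeLi and CuI), Et2O, −40 → 0 °C; then MeI, 0 → 25 °C
Reagents that add atoms: lithium dimethylcuprate [Li+].C[Cu-]C; iodomethane CI
Why: Corey–Posner gem-dimethylation (halogen–copper exchange, methyl migration, alkylation by MeI) with retention of the ring stereocentres.

Step 17
Reactants: 26 gem-dimethylcyclopropane
Product: 27 C15 alcohol (26 with the silyl ether cleaved)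
Conditions: Bu4NF, THF, 50 °C
Reagents that add atoms: none
Why: Fluoride cleavage of the triisopropylsilyl ether.

Step 18
Reactants: 27 C15 alcohol
Product: 28 S-methyl xanthate of 27
Conditions: NaH, THF, 0 °C; CS2; MeI, 25 °C
Reagents that add atoms: carbon disulfide S=C=S; iodomethane CI
Why: Xanthate formation activates the secondary alcohol for radical deoxygenation.

Step 19
Reactants: 28 S-methyl xanthate of 27
Product: 29 C15-deoxy compound (O7,O9-dibenzyl ether of the target skeleton with CH2 at C5 and no CHO groups)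
Conditions: n-Bu3SnH, AIBN (cat.), toluene, 110 °C
Reagents that add atoms: none
Why: Barton–McCombie deoxygenation turns the carbinol carbon into CH2, removing that stereocentre.

Step 20
Reactants: 29 C15-deoxy compound
Product: 30 C5 methyl ether of 29 (C5 epimers)
Conditions: DDQ (1.3 equiv), MeOH (10 equiv), CH2Cl2, 0 °C
Reagents that add atoms: methanol CO
Why: DDQ abstracts hydride from the benzylic CH2, which is activated by three ortho/para oxygens, and methanol traps the cation; the epimer mixture is erased in step 21.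

Step 21
Reactants: 30 C5 methyl ether of 29 (C5 epimers)
Product: 31 C5 methallyl compound (2-methylprop-2-enyl at C5 in the target configuration)
Conditions: methallyltrimethylsilane (3 equiv), Me3SiOTf (20 mol %), CH2Cl2, −78 °C
Reagents that add atoms: trimethyl(2-methylprop-2-en-1-yl)silane CC(=C)C[Si](C)(C)C
Why: SN1 Hosomi–Sakurai allylation; the planar benzylic cation is attacked on its exo face (side of the one-carbon bridge C17), since the other face is screened by the endo hydrogens of the C14–C15 bridge, which sets C5.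

Step 22
Reactants: 31 C5 methallyl compound
Product: 32 bis-deformyl target (5-isobutyl compound with two free phenols)
Conditions: H2 (1 atm), 10% Pd/C, EtOAc/EtOH, 25 °C
Reagents that add atoms: none
Why: Hydrogenation of the 1,1-disubstituted alkene to isobutyl and hydrogenolysis of both benzyl ethers; the isolated gem-dimethylcyclopropane is inert under these conditions.

Step 23
Reactants: 32 bis-deformyl target
Product: 33 CNP0202714.1 (target)
Conditions: Cl2CHOMe (6 equiv), TiCl4 (6 equiv), CH2Cl2, −78 → 0 °C; then H2O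
Reagents that add atoms: dichloro(methoxy)methane COC(Cl)Cl; water O
Why: Twofold Rieche formylation (one equivalent of the dichloromethyl ether per formyl group) at the two remaining aromatic positions, each flanked by two oxygens; no stereocentre is affected.

## Compound list

1 | 5-bromobenzene-1,3-diol | Oc1cc(O)cc(Br)c1 | starting material
2 | benzyl bromide | BrCc1ccccc1 | starting material
3 | 1,3-bis(benzyloxy)-5-bromobenzene | Brc1cc(OCc2ccccc2)cc(OCc2ccccc2)c1 | intermediate
4 | iminium chloride {[2,4-bis(benzyloxy)-6-bromophenyl]methylidene}dimethylammonium chloride | C[N+](C)=Cc1c(Br)cc(OCc2ccccc2)cc1OCc1ccccc1.[Cl-] | intermediate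
5 | 2,4-bis(benzyloxy)-6-bromobenzaldehyde | O=Cc1c(Br)cc(OCc2ccccc2)cc1OCc1ccccc1 | intermediate
6 | cyclopentane-1,3-dione | O=C1CCC(=O)C1 | starting material
7 | alkylidene dione 2-{[2,4-bis(benzyloxy)-6-bromophenyl]methylidene}cyclopentane-1,3-dione | O=C1CCC(=O)C1=Cc1c(Br)cc(OCc2ccccc2)cc1OCc1ccccc1 | intermediate
8 | 2-{[2,4-bis(benzyloxy)-6-bromophenyl]methyl}cyclopentane-1,3-dione | O=C1CCC(=O)C1Cc1c(Br)cc(OCc2ccccc2)cc1OCc1ccccc1 | intermediate
9 | 2-{[2,4-bis(benzyloxy)-6-bromophenyl]methyl}-2-methylcyclopentane-1,3-dione | O=C1CCC(=O)C1(C)Cc1c(Br)cc(OCc2ccccc2)cc1OCc1ccccc1 | intermediate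
10 | (2S,3S)-2-(ArCH2)-3-hydroxy-2-methylcyclopentan-1-one | O=C1CC[C@H](O)[C@]1(C)Cc1c(Br)cc(OCc2ccccc2)cc1OCc1ccccc1 | intermediate
11 | (2S,3S)-2-(ArCH2)-2-methyl-3-(triisopropylsilyloxy)cyclopentan-1-one | O=C1CC[C@H](O[Si](C(C)C)(C(C)C)C(C)C)[C@]1(C)Cc1c(Br)cc(OCc2ccccc2)cc1OCc1ccccc1 | intermediate
12 | triethylsilyl enol ether (4S,5S)-5-(ArCH2)-5-methyl-1-(triethylsilyloxy)-4-(triisopropylsilyloxy)cyclopent-1-ene | CC[Si](CC)(CC)OC1=CC[C@H](O[Si](C(C)C)(C(C)C)C(C)C)[C@]1(C)Cc1c(Br)cc(OCc2ccccc2)cc1OCc1ccccc1 | intermediate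
13 | (2S,3S)-2-(ArCH2)-2-methyl-5-(triethylsilyloxy)-3-(triisopropylsilyloxy)cyclopentan-1-one (C5 epimers) | O=C1C(O[Si](CC)(CC)CC)C[C@H](O[Si](C(C)C)(C(C)C)C(C)C)[C@]1(C)Cc1c(Br)cc(OCc2ccccc2)cc1OCc1ccccc1 | intermediate
14 | bis-silyl enediol ether (4S,5S)-5-(ArCH2)-5-methyl-2-(triethylsilyloxy)-4-(triisopropylsilyloxy)-1-(trimethylsilyloxy)cyclopent-1-ene | C[Si](C)(C)OC1=C(O[Si](CC)(CC)CC)C[C@H](O[Si](C(C)C)(C(C)C)C(C)C)[C@]1(C)Cc1c(Br)cc(OCc2ccccc2)cc1OCc1ccccc1 | intermediate
15 | (2S,3S,5R)-2-(ArCH2)-2-methyl-5-(3-oxobutyl)-5-(triethylsilyloxy)-3-(triisopropylsilyloxy)cyclopentan-1-one | O=C1[C@@](O[Si](CC)(CC)CC)(CCC(C)=O)C[C@H](O[Si](C(C)C)(C(C)C)C(C)C)[C@]1(C)Cc1c(Br)cc(OCc2ccccc2)cc1OCc1ccccc1 | intermediate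
16 | (2S,3R,7aR)-3-(ArCH2)-3-methyl-7a-(triethylsilyloxy)-2-(triisopropylsilyloxy)-1,2,3,6,7,7a-hexahydro-5H-inden-5-one | O=C1CC[C@@]2(O[Si](CC)(CC)CC)C[C@H](O[Si](C(C)C)(C(C)C)C(C)C)[C@](C)(Cc3c(Br)cc(OCc4ccccc4)cc3OCc3ccccc3)C2=C1 | intermediate
17 | selenide (6-phenylselanyl derivative of 16) | O=C1C([Se]c3ccccc3)C[C@@]2(O[Si](CC)(CC)CC)C[C@H](O[Si](C(C)C)(C(C)C)C(C)C)[C@](C)(Cc3c(Br)cc(OCc4ccccc4)cc3OCc3ccccc3)C2=C1 | intermediate
18 | selenoxide (6-phenylseleninyl derivative of 16) | O=C1C([Se](=O)c3ccccc3)C[C@@]2(O[Si](CC)(CC)CC)C[C@H](O[Si](C(C)C)(C(C)C)C(C)C)[C@](C)(Cc3c(Br)cc(OCc4ccccc4)cc3OCc3ccccc3)C2=C1 | intermediate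
19 | (2S,3R,7aS)-3-(ArCH2)-3-methyl-7a-(triethylsilyloxy)-2-(triisopropylsilyloxy)-1,2,3,7a-tetrahydro-5H-inden-5-one | O=C1C=C[C@@]2(O[Si](CC)(CC)CC)C[C@H](O[Si](C(C)C)(C(C)C)C(C)C)[C@](C)(Cc3c(Br)cc(OCc4ccccc4)cc3OCc3ccccc3)C2=C1 | intermediate
20 | (2S,3R,7aS)-3-(ArCH2)-7a-hydroxy-3-methyl-2-(triisopropylsilyloxy)-1,2,3,7a-tetrahydro-5H-inden-5-one | O=C1C=C[C@@]2(O)C[C@H](O[Si](C(C)C)(C(C)C)C(C)C)[C@](C)(Cc3c(Br)cc(OCc4ccccc4)cc3OCc3ccccc3)C2=C1 | intermediate
21 | (2S,3R,7S,7aS)-3-(ArCH2)-7a-hydroxy-3,7-dimethyl-2-(triisopropylsilyloxy)-1,2,3,6,7,7a-hexahydro-5H-inden-5-one | O=C1C[C@H](C)[C@@]2(O)C[C@H](O[Si](C(C)C)(C(C)C)C(C)C)[C@](C)(Cc3c(Br)cc(OCc4ccccc4)cc3OCc3ccccc3)C2=C1 | intermediate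
22 | tosylhydrazone of 21 | Cc1ccc(cc1)S(=O)(=O)NN=C1C[C@H](C)[C@@]2(O)C[C@H](O[Si](C(C)C)(C(C)C)C(C)C)[C@](C)(Cc3c(Br)cc(OCc4ccccc4)cc3OCc3ccccc3)C2=C1 | intermediate
23 | (2S,3R,3aR,7S,7aS)-3-(ArCH2)-3,7-dimethyl-2-(triisopropylsilyloxy)-2,3,3a,6,7,7a-hexahydro-1H-inden-7a-ol | C1[C@H](C)[C@@]2(O)C[C@H](O[Si](C(C)C)(C(C)C)C(C)C)[C@](C)(Cc3c(Br)cc(OCc4ccccc4)cc3OCc3ccccc3)[C@H]2C=C1 | intermediate
24 | bridged aryl ether (23 whose 7a-oxygen is bonded to the former C–Br carbon) | C1c2c(OCc3ccccc3)cc(OCc3ccccc3)cc2O[C@]23C[C@H](O[Si](C(C)C)(C(C)C)C(C)C)[C@@]1(C)[C@H]2C=CC[C@@H]3C | intermediate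
25 | dibromocyclopropane (24 carrying CBr2 across C18=C19) | C1c2c(OCc3ccccc3)cc(OCc3ccccc3)cc2O[C@]23C[C@H](O[Si](C(C)C)(C(C)C)C(C)C)[C@@]1(C)[C@H]2[C@H]1[C@@H](C[C@@H]3C)C1(Br)Br | intermediate
26 | gem-dimethylcyclopropane (25 with both Br replaced by CH3) | C1c2c(OCc3ccccc3)cc(OCc3ccccc3)cc2O[C@]23C[C@H](O[Si](C(C)C)(C(C)C)C(C)C)[C@@]1(C)[C@H]2[C@H]1[C@@H](C[C@@H]3C)C1(C)C | intermediate
27 | C15 alcohol (26 with the silyl ether cleaved) | C1c2c(OCc3ccccc3)cc(OCc3ccccc3)cc2O[C@]23C[C@H](O)[C@@]1(C)[C@H]2[C@H]1[C@@H](C[C@@H]3C)C1(C)C | intermediate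
28 | S-methyl xanthate of 27 | C1c2c(OCc3ccccc3)cc(OCc3ccccc3)cc2O[C@]23C[C@H](OC(=S)SC)[C@@]1(C)[C@H]2[C@H]1[C@@H](C[C@@H]3C)C1(C)C | intermediate
29 | C15-deoxy compound (O7,O9-dibenzyl ether of the target skeleton with CH2 at C5 and no CHO groups) | C1c2c(OCc3ccccc3)cc(OCc3ccccc3)cc2O[C@]23CC[C@@]1(C)[C@H]2[C@H]1[C@@H](C[C@@H]3C)C1(C)C | intermediate
30 | C5 methyl ether of 29 (C5 epimers) | COC1c2c(OCc3ccccc3)cc(OCc3ccccc3)cc2O[C@]23CC[C@@]1(C)[C@H]2[C@H]1[C@@H](C[C@@H]3C)C1(C)C | intermediate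
31 | C5 methallyl compound (2-methylprop-2-enyl at C5 in the target configuration) | CC(=C)C[C@H]1c2c(OCc3ccccc3)cc(OCc3ccccc3)cc2O[C@]23CC[C@@]1(C)[C@H]2[C@H]1[C@@H](C[C@@H]3C)C1(C)C | intermediate
32 | bis-deformyl target (5-isobutyl compound with two free phenols) | CC(C)C[C@H]1c2c(O)cc(O)cc2O[C@]23CC[C@@]1(C)[C@H]2[C@H]1[C@@H](C[C@@H]3C)C1(C)C | intermediate
33 | CNP0202714.1 | CC(C)C[C@H]1c2c(O)c(C=O)c(O)c(C=O)c2O[C@]23CC[C@@]1(C)[C@H]2[C@H]1[C@@H](C[C@@H]3C)C1(C)C | target

## Step count and risks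

Total steps: 23. Longest linear sequence: 23 steps (1 → 33).

Step 9 (aldol closure onto a ketone flanked by two quaternary carbons). If the closure stalls or retro-Michael cleavage wins, the fallback sets out from 13. Its enediol ether 14 is added under the step-8 conditions to dimethyl (2-oxobut-3-en-1-yl)phosphonate instead of methyl vinyl ketone, giving the β-ketophosphonate F1. NaH in THF at 25 °C then closes the ring by an irreversible intramolecular Horner–Wadsworth–Emmons olefination, and the route is rejoined at 16.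

Step 14 (copper-mediated closure of a seven-membered bridged ether from a hindered tertiary alcohol). If the coupling fails, the fallback sets out from 23 and drops the metal-catalysed C–O coupling. NaNH2/NaOt-Bu in THF at 40 °C eliminates HBr to the aryne F2. The neighbouring tertiary alkoxide adds to the aryne carbon meta to the benzyloxy group, leaving the anion ortho to OBn, and protonation returns to the route at 24.

Step 21 (facial selectivity at the benzylic carbon). If the allylsilane enters from the other face and gives mainly the C5 epimer, the order of bond formation is inverted, setting out from 29. DDQ in wet CH2Cl2 gives the benzylic ketone F3. i-BuMgBr with CeCl3 in THF at −78 °C adds to it to give the tertiary benzylic alcohol F4. Et3SiH with BF3·OEt2 at −78 °C (ionic hydrogenation) then delivers hydride to the face the allylsilane had taken, which leaves isobutyl on the required face and gives the dibenzyl ether F5. Hydrogenolysis under the step-22 conditions returns to the route at 32.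

Further compounds

F1 | step 9 | β-ketophosphonate analogue of 15 (CH2P(O)(OMe)2 in place of the terminal CH3) | O=C1[C@@](O[Si](CC)(CC)CC)(CCC(=O)CP(=O)(OC)OC)C[C@H](O[Si](C(C)C)(C(C)C)C(C)C)[C@]1(C)Cc1c(Br)cc(OCc2ccccc2)cc1OCc1ccccc1
F2 | step 14 | aryne from 23 (C–Br and the adjacent aromatic C–H replaced by a formal triple bond) | C1[C@H](C)[C@@]2(O)C[C@H](O[Si](C(C)C)(C(C)C)C(C)C)[C@](C)(CC3=C(OCc4ccccc4)C=C(OCc4ccccc4)C#C3)[C@H]2C=C1
F3 | step 21 | benzylic ketone of 29 (C5=O) | O=C1c2c(OCc3ccccc3)cc(OCc3ccccc3)cc2O[C@]23CC[C@@]1(C)[C@H]2[C@H]1[C@@H](C[C@@H]3C)C1(C)C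
F4 | step 21 | tertiary benzylic alcohol from F3 carrying isobutyl at C5 (C5 epimers) | CC(C)CC1(O)c2c(OCc3ccccc3)cc(OCc3ccccc3)cc2O[C@]23CC[C@@]1(C)[C@H]2[C@H]1[C@@H](C[C@@H]3C)C1(C)C
F5 | step 21 | O7,O9-dibenzyl ether of 32 | CC(C)C[C@H]1c2c(OCc3ccccc3)cc(OCc3ccccc3)cc2O[C@]23CC[C@@]1(C)[C@H]2[C@H]1[C@@H](C[C@@H]3C)C1(C)C
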